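Late in the two earlier runs, at 80.0 s, Friday's flask still held 63.8% of its starting material and Tuesday's 18.7%. Both had the same charge and the same held gas, and they differed in initiator, 17 mM against 240 mM.

| flask | starting material | gas | initiator | remark | time |
|---|---|---|---|---|---|
| Friday's | 0.80 M | 200 mM (held) | 17 mM | run made earlier |  |
| Tuesday's | 0.80 M | 200 mM (held) | 240 mM | run made earlier |  |
| larch | 0.80 M | 200 mM (held) | 400 mM |  | 2.0 min |
| ash | 0.80 M | 200 mM (held) | 120 mM |  | 2.0 min |
| maple | 0.80 M | 200 mM (held) | 30 mM |  | 2.0 min |
| alder | 0.80 M | 200 mM (held) | 40 mM |  | 2.0 min |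

| run | time / s | product / % | starting material / % |
|---|---|---|---|
| Friday's | 10.0 | 5.4 | 94.8 |
| Friday's | 15.0 | 9.3 | 91.6 |
| Friday's | 25.0 | 14.7 | 84.1 |
| Friday's | 40.0 | 20.7 | 79.4 |
| Friday's | 60.0 | 29.3 | 70.4 |
| Friday's | 80.0 | 36.3 | 63.8 |
| Tuesday's | 10.0 | 19.5 | 80.7 |
| Tuesday's | 12.0 | 22.9 | 76.2 |
| Tuesday's | 25.0 | 40.9 | 57.8 |
| Tuesday's | 40.0 | 56.0 | 41.2 |
| Tuesday's | 50.0 | 64.5 | 35.0 |
| Tuesday's | 60.0 | 71.7 | 28.1 |
| Tuesday's | 80.0 | 79.6 | 18.7 |

(readings scatter by 1 percentage point)

- the numbers in the tables scatter by 1 percentage point (one standard deviation)
- at the start none of the gas is in solution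

- all flasks from highest to lowest amount of product, in percent of the starting material charged, at 2.0 min (larch / ash / maple / alder)
- the same order at 12 s (larch / ash / maple / alder)
- the amount of product, in percent of the starting material charged of the flask you put first, at 2.0 min
- the amount of product, in percent of the starting material charged of the flask you put last, at 2.0 min

These numbers do not seem to go together: Tuesday had 14.1 times the initiator, yet its rate constant, the log of charged over left divided by time, read 0.0210 s⁻¹ against Friday's 0.00562 s⁻¹, a ratio of 3.74.

I cleared this up by reckoning. Tuesday's constant reads 0.0222 s⁻¹ at 40.0 s, close to its value at the last reading, so Tuesday's run reads as pseudo-first-order in starting material. The root of the initiator ratio is 3.76, close to the ratio of the two constants, so the order in initiator reads as a half, as in a radical chain.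

I therefore carried one number, the two-minute exponent, meaning the log of charged over left reckoned for Tuesday's initiator charge at 2.0 min: 2.51. For any of these flasks it is multiplied by the root of the initiator ratio to Tuesday's. Product and starting material added to 98.3% in Tuesday's reading at 80.0 s, so I took the product as the charge less what is left. That gave me 96.1% in larch and 58.9% in maple. So I put the flasks in the order of their initiator charges at both times.

The forecast gave larch > ash > alder > maple at 2.0 min and larch > ash > alder > maple at 12 s, with 96% (90% to 98%) for the first flask and 60% (56% to 64%) for the last, which is higher than my figure. Its ground was “a square-root dependence, as in a radical chain”.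

The flasks came out larch > ash > alder > maple at 2.0 min and larch > ash > alder > maple at 12 s, with 95.7% of product in larch and 57.6% in maple.

    initiator → 2 initiating radical (k = 0.00300 s⁻¹)
    starting material + initiating radical → chain carrier (k = 6900 M⁻¹ s⁻¹)
    partner + chain carrier ⇌ product + initiating radical (K = 90.0, k = 83000 M⁻¹ s⁻¹)
    2 initiating radical → ended chains (k = 7.00 × 10⁷ M⁻¹ s⁻¹)
    partner → decomposed reagent (k = 9.40 × 10⁻⁴ s⁻¹)
    gas ⇌ partner, rate k6*(csat - [partner]) (kL = 0.480 s⁻¹)

In maple the partner stood at 0.192 M at 1.00 min and 0.195 M at 2.00 min, near its saturation of 200 mM, while the starting material went from 63.8% to 42.4%. Over the same minute the initiator went from 83.5% to 69.8% of its charge. Maple's exponent was 0.889 as reckoned and 0.859 from what remained. Scaled to a neighbour of larch with 1.6 M of initiator, the exponent leaves 0.151% of the starting material; that flask held 0.19% at 2.00 min.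

(The runs were generated by integration with constants of no real substance; noise was put on by code.)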